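**Retrosynthetic overview**
- The strategy rests on C9: it is a lone hydroxymethyl on C8, the carbon that carries the ring B aryl ether oxygen and sits next to the benzylic C7–O. The C8–C9 bond is therefore cut to formaldehyde plus the Z enol silane of a C7 ketone (a 1-aryl-2-aryloxyethanone).
- C7 is set afterwards from C8 by non-chelated (Felkin–Anh) hydride addition to the C9-silylated ketone, giving the threo (7R,8R) arrangement.
- The achiral aryloxy ketone comes from SN2 displacement of a ring A phenacyl bromide by the ring B phenoxide; the ring A glyceryl ether comes from a Mitsunobu reaction and the ring B side chain from hydroboration.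
- No ring is formed in the route: both benzene rings and the 1,3-dioxane acetonide are bought.

Key step: step 7

**Remarks and assumptions**
- Numbering: C7 is the benzylic carbinol carbon, C8 the aryloxy-bearing carbon, C9 the hydroxymethyl carbon. In the propane names C1 = C7, C2 = C8, C3 = C9. The target is (7R,8R), the threo isomer.
- Abbreviations in names: ArA = 4-[(2,2-dimethyl-1,3-dioxan-5-yl)oxy]-3,5-dimethoxyphenyl; ArB-oxy = 4-[3-(tert-butyldimethylsilyloxy)propyl]-2,6-dimethoxyphenoxy.
- Assumption: the (R,R) antipode of the bipyridine diol is taken to give (R) at C8. The sense of induction is not established for an enolate with an aryloxy group on the nucleophilic carbon, so the (S,S) antipode would be used if the opposite sense is found.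
- Metal enolates, alkoxides and other metal-bound species that exist only in solution are treated as mechanistic species and are not numbered.

**Route**

Step 1
Reactants: 1 acetosyringone; 2 2,2-dimethyl-1,3-dioxan-5-ol
Product: 3 1-ArA-ethan-1-one (1-{4-[(2,2-dimethyl-1,3-dioxan-5-yl)oxy]-3,5-dimethoxyphenyl}ethan-1-one)
Conditions: PPh3, DIAD, THF, 0 → 50 °C
Reagents that add atoms: none
Why: Mitsunobu etherification, in which the phenol (acidified by the para acetyl group) protonates the betaine and its phenoxide displaces the oxyphosphonium of 2 by SN2; the carbinol carbon of 2 is not a stereocentre, so inversion has no consequence.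

Step 2
Reactants: 3 1-ArA-ethan-1-one
Product: 5 2-bromo-1-ArA-ethan-1-one, via trimethylsilyl enol ether 4 (not isolated)
Conditions: LiN(SiMe3)2, TMSCl, THF, −78 °C; then NBS, −78 → 0 °C
Reagents that add atoms: N-bromosuccinimide, O=C1CCC(=O)N1Br; chlorotrimethylsilane, C[Si](C)(C)Cl (its silyl group is present in 4 only)
Why: Kinetic deprotonation of the methyl ketone with in situ silylation gives enol silane 4, whose electrophilic bromination by NBS should stop at the monobromide and produces no HBr, so the acetonide and the electron-rich ring are spared.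

Step 3
Reactants: 6 4-allyl-2,6-dimethoxyphenol
Product: 8 4-(3-hydroxypropyl)-2,6-dimethoxyphenol, via bis(9-BBN) borane 7 (not isolated)
Conditions: 9-BBN (2.3 equiv), THF, 0 °C → rt; then NaOH (aq), H2O2, 0 °C
Reagents that add atoms: hydrogen peroxide, OO; 9-borabicyclo[3.3.1]nonane, B1C2CCCC1CCC2 (its boryl groups are present in 7 only)
Why: Hydroboration–oxidation, with anti-Markovnikov addition of 9-BBN to the terminal alkene (the phenol is carried as its borinate, hence the excess) and alkaline peroxide oxidation of the C–B bond to the primary alcohol.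

Step 4
Reactants: 8 4-(3-hydroxypropyl)-2,6-dimethoxyphenol
Product: 9 4-[3-(tert-butyldimethylsilyloxy)propyl]-2,6-dimethoxyphenol
Conditions: TBSCl (1.05 equiv), imidazole, CH2Cl2, 0 °C
Reagents that add atoms: tert-butyldimethylsilyl chloride, CC(C)(C)[Si](C)(C)Cl
Why: Selective silylation, since the unhindered primary alcohol should react much faster than the phenol, which is flanked by and hydrogen-bonded to two methoxy groups.

Step 5
Reactants: 5 2-bromo-1-ArA-ethan-1-one; 9 4-[3-(tert-butyldimethylsilyloxy)propyl]-2,6-dimethoxyphenol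
Product: 10 1-ArA-2-(ArB-oxy)ethan-1-one
Conditions: K2CO3, acetone, 50 °C
Reagents that add atoms: none
Why: Williamson ether synthesis by SN2 displacement of the activated primary phenacyl bromide by the potassium phenoxide of 9, the standard construction of 2-aryloxy-1-arylethanones, which puts the hindered ether in place before any stereocentre exists.

Step 6
Reactants: 10 1-ArA-2-(ArB-oxy)ethan-1-one
Product: 11 (Z)-1-ArA-2-(ArB-oxy)-1-(trimethylsilyloxy)ethene (silyloxy and aryloxy groups cis, ring A trans to the aryloxy group)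
Conditions: LiN(SiMe3)2, THF, −78 °C; then TMSCl, Et3N, −78 → 0 °C; pentane, filtration, no aqueous work-up
Reagents that add atoms: chlorotrimethylsilane, C[Si](C)(C)Cl
Why: Kinetic enolisation and O-silylation, in which the Z enolate (aryloxy cis to the enolate oxygen, favoured by lithium chelation and by avoidance of allylic strain with ring A) is trapped as the Z enol silane and the non-aqueous work-up avoids hydrolysis.

Step 7
Reactants: 11 (Z)-1-ArA-2-(ArB-oxy)-1-(trimethylsilyloxy)ethene; 12 formaldehyde (as 37% aqueous solution)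
Product: 13 (2R)-1-ArA-2-(ArB-oxy)-3-hydroxypropan-1-one
Conditions: HCHO (37% aq, 5 equiv), Sc(OTf)3 (10 mol %), (R,R)-6,6'-bis(1-hydroxy-2,2-dimethylpropyl)-2,2'-bipyridine (12 mol %), DME/H2O 9:1, −20 °C
Reagents that add atoms: none
Why: Proposed new method: Sc(OTf)3 bound to the C2-symmetric bipyridine diol keeps its Lewis acidity in water and activates formaldehyde, the nucleophilic C8 of enol silane 11 attacks it through an open transition state, and the silyl group is then lost to water to give β-hydroxy ketone 13 with the new C8–C9 bond. The closest known reaction type is the Sc(OTf)3/chiral bipyridine hydroxymethylation of α-alkyl aryl ketone silicon enolates with aqueous formaldehyde (a catalytic enantioselective Mukaiyama aldol in aqueous medium); an enolate with an aryloxy group on the nucleophilic carbon has not been shown in it, although Mukaiyama aldols of α-alkoxy enol silanes in general are routine. No ring is closed. The one new stereocentre, C8, is controlled by the ligand-bound trivalent scandium complex, whose tert-butyl carbinol arms shield one face of approach of the enolate to the coordinated formaldehyde. The step needs enantioface selectivity only, and the substrate supports it by offering a single Z double-bond geometry, as do the Z propiophenone enolates of the known reaction. The near-neutral medium at −20 °C should spare the acidic C8–H, the acetonide and the primary silyl ether and should not promote retro-aldol loss of formaldehyde.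

Step 8
Reactants: 13 (2R)-1-ArA-2-(ArB-oxy)-3-hydroxypropan-1-one
Product: 14 (2R)-1-ArA-2-(ArB-oxy)-3-(tert-butyldimethylsilyloxy)propan-1-one
Conditions: TBSOTf, 2,6-lutidine, CH2Cl2, −78 °C
Reagents that add atoms: tert-butyldimethylsilyl trifluoromethanesulfonate, CC(C)(C)[Si](C)(C)OS(=O)(=O)C(F)(F)F
Why: Silyl triflate silylation of the primary alcohol at low temperature with a weak, hindered base, which should avoid enolisation at C8 and retro-aldol, and which gives a bulky, poorly coordinating ether at C9 for the non-chelated reduction.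

Step 9
Reactants: 14 (2R)-1-ArA-2-(ArB-oxy)-3-(tert-butyldimethylsilyloxy)propan-1-one
Product: 15 (1R,2R)-1-ArA-2-(ArB-oxy)-3-(tert-butyldimethylsilyloxy)propan-1-ol
Conditions: LiBH(sBu)3, THF, −78 °C; then H2O
Reagents that add atoms: none
Why: Felkin–Anh (polar) hydride addition, in which the C8–OAr bond lies anti to the incoming bulky hydride and the hydride passes the C8 hydrogen, so the (8R) ketone should give the (7R) alcohol, the threo (syn) isomer; the hindered borohydride in THF and the silyl ether at C9 disfavour chelation.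

Step 10
Reactants: 15 (1R,2R)-1-ArA-2-(ArB-oxy)-3-(tert-butyldimethylsilyloxy)propan-1-ol
Product: 16 (1R,2R)-1-{4-[(1,3-dihydroxypropan-2-yl)oxy]-3,5-dimethoxyphenyl}-2-[4-(3-hydroxypropyl)-2,6-dimethoxyphenoxy]propane-1,3-diol (target, CNP0186584.2)
Conditions: AcOH/THF/H2O 3:1:1, 40 °C
Reagents that add atoms: none
Why: Acid hydrolysis that should remove both primary tert-butyldimethylsilyl ethers and the 1,3-dioxane acetonide in one operation, while the benzylic C7 alcohol (on a ring whose para oxygen is twisted by two ortho methoxy groups) should not ionise in acetic acid, so C7 and C8 are kept.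

**Compound list**
1 | acetosyringone, 1-(4-hydroxy-3,5-dimethoxyphenyl)ethan-1-one | CC(=O)c1cc(OC)c(O)c(OC)c1 | starting material
2 | 2,2-dimethyl-1,3-dioxan-5-ol | CC1(C)OCC(O)CO1 | starting material
3 | 1-{4-[(2,2-dimethyl-1,3-dioxan-5-yl)oxy]-3,5-dimethoxyphenyl}ethan-1-one | CC(=O)c1cc(OC)c(OC2COC(C)(C)OC2)c(OC)c1 | intermediate
4 | ({1-{4-[(2,2-dimethyl-1,3-dioxan-5-yl)oxy]-3,5-dimethoxyphenyl}ethenyl}oxy)trimethylsilane | C=C(O[Si](C)(C)C)c1cc(OC)c(OC2COC(C)(C)OC2)c(OC)c1 | intermediate (not isolated)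
5 | 2-bromo-1-{4-[(2,2-dimethyl-1,3-dioxan-5-yl)oxy]-3,5-dimethoxyphenyl}ethan-1-one | O=C(CBr)c1cc(OC)c(OC2COC(C)(C)OC2)c(OC)c1 | intermediate
6 | 4-allyl-2,6-dimethoxyphenol | C=CCc1cc(OC)c(O)c(OC)c1 | starting material
7 | 9-{3-[4-(9-borabicyclo[3.3.1]nonan-9-yloxy)-3,5-dimethoxyphenyl]propyl}-9-borabicyclo[3.3.1]nonane | COc1cc(CCCB2C3CCCC2CCC3)cc(OC)c1OB1C2CCCC1CCC2 | intermediate (not isolated)
8 | 4-(3-hydroxypropyl)-2,6-dimethoxyphenol | OCCCc1cc(OC)c(O)c(OC)c1 | intermediate
9 | 4-[3-(tert-butyldimethylsilyloxy)propyl]-2,6-dimethoxyphenol | CC(C)(C)[Si](C)(C)OCCCc1cc(OC)c(O)c(OC)c1 | intermediate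
10 | 2-{4-[3-(tert-butyldimethylsilyloxy)propyl]-2,6-dimethoxyphenoxy}-1-{4-[(2,2-dimethyl-1,3-dioxan-5-yl)oxy]-3,5-dimethoxyphenyl}ethan-1-one | COc1cc(C(=O)COc2c(OC)cc(CCCO[Si](C)(C)C(C)(C)C)cc2OC)cc(OC)c1OC1COC(C)(C)OC1 | intermediate
11 | (Z)-enol silane: {[(Z)-2-{4-[3-(tert-butyldimethylsilyloxy)propyl]-2,6-dimethoxyphenoxy}-1-{4-[(2,2-dimethyl-1,3-dioxan-5-yl)oxy]-3,5-dimethoxyphenyl}ethenyl]oxy}trimethylsilane | COc1cc(/C(O[Si](C)(C)C)=C/Oc2c(OC)cc(CCCO[Si](C)(C)C(C)(C)C)cc2OC)cc(OC)c1OC1COC(C)(C)OC1 | intermediate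
12 | formaldehyde | C=O | starting material
13 | (2R)-2-{4-[3-(tert-butyldimethylsilyloxy)propyl]-2,6-dimethoxyphenoxy}-1-{4-[(2,2-dimethyl-1,3-dioxan-5-yl)oxy]-3,5-dimethoxyphenyl}-3-hydroxypropan-1-one | COc1cc(C(=O)[C@@H](CO)Oc2c(OC)cc(CCCO[Si](C)(C)C(C)(C)C)cc2OC)cc(OC)c1OC1COC(C)(C)OC1 | intermediate
14 | (2R)-3-(tert-butyldimethylsilyloxy)-2-{4-[3-(tert-butyldimethylsilyloxy)propyl]-2,6-dimethoxyphenoxy}-1-{4-[(2,2-dimethyl-1,3-dioxan-5-yl)oxy]-3,5-dimethoxyphenyl}propan-1-one | COc1cc(C(=O)[C@@H](CO[Si](C)(C)C(C)(C)C)Oc2c(OC)cc(CCCO[Si](C)(C)C(C)(C)C)cc2OC)cc(OC)c1OC1COC(C)(C)OC1 | intermediate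
15 | (1R,2R)-3-(tert-butyldimethylsilyloxy)-2-{4-[3-(tert-butyldimethylsilyloxy)propyl]-2,6-dimethoxyphenoxy}-1-{4-[(2,2-dimethyl-1,3-dioxan-5-yl)oxy]-3,5-dimethoxyphenyl}propan-1-ol | COc1cc([C@@H](O)[C@@H](CO[Si](C)(C)C(C)(C)C)Oc2c(OC)cc(CCCO[Si](C)(C)C(C)(C)C)cc2OC)cc(OC)c1OC1COC(C)(C)OC1 | intermediate
16 | (1R,2R)-1-{4-[(1,3-dihydroxypropan-2-yl)oxy]-3,5-dimethoxyphenyl}-2-[4-(3-hydroxypropyl)-2,6-dimethoxyphenoxy]propane-1,3-diol | COc1cc([C@@H](O)[C@@H](CO)Oc2c(OC)cc(CCCO)cc2OC)cc(OC)c1OC(CO)CO | target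

**Step count**
Total: 10 steps. Longest linear sequence: 8 steps (steps 1, 2, 5–10 from acetosyringone; equally steps 3, 4, 5–10 from 4-allyl-2,6-dimethoxyphenol).

**Steps most likely to fail**

1. Step 7 (proposed new method). The catalyst may discriminate the enolate faces poorly, because the aryloxy group on the nucleophilic carbon is larger and more Lewis basic than the alkyl group of the known substrates and may itself bind scandium. The enol silane may also hydrolyse back to the ketone faster than it adds to formaldehyde.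
 Fallback (known chemistry, auxiliary-controlled aldol that forms C7–C8 and not C8–C9): it sets out from phenol 9 and alcohol 2 and comes back to the route at target 16.
 - Phenol 9 is alkylated with ethyl bromoacetate (K2CO3, acetone) to ethyl {4-[3-(tert-butyldimethylsilyloxy)propyl]-2,6-dimethoxyphenoxy}acetate F1.
 - F1 is saponified (LiOH, THF/H2O) to the aryloxyacetic acid F2.
 - F2 is activated with pivaloyl chloride/Et3N as the mixed pivalic anhydride F3 and joined to (S)-4-benzyloxazolidin-2-one (LiCl) to give the N-(aryloxyacetyl)oxazolidinone F4.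
 - Syringaldehyde is etherified with alcohol 2 under the Mitsunobu conditions of step 1 to give 4-[(2,2-dimethyl-1,3-dioxan-5-yl)oxy]-3,5-dimethoxybenzaldehyde F5.
 - The dibutylboron Z enolate of F4 (Bu2BOTf, iPr2NEt, CH2Cl2, −78 °C) adds to F5 in an Evans syn aldol reaction to give the (2S,3R) aldol adduct F6. In it the aryloxy and hydroxy groups are syn, which is the threo (7R,8R) arrangement.
 - LiBH4 (THF, H2O, 0 °C) removes the auxiliary and gives the (1R,2R) diol F7, which under the conditions of step 10 should give target 16.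

2. Step 9. Hydride may add with poor facial selectivity if lithium bridges the ketone oxygen and the aryloxy oxygen, so that chelation-controlled delivery to the other face competes and erodes the threo preference.
 Fallback (inversion instead of direct formation): it sets out from ketone 14 and comes back at alcohol 15.
 - Ketone 14 is reduced deliberately under chelation control (Zn(BH4)2, Et2O, −20 °C) to the erythro (1S,2R) alcohol F8.
 - C7 is inverted by Mitsunobu esterification with 4-nitrobenzoic acid (PPh3, DIAD, toluene) to the (1R,2R) 4-nitrobenzoate F9.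
 - Methanolysis (K2CO3, MeOH) should return alcohol 15.

3. Step 1. Displacement at a secondary carbinol carbon flanked by two ring oxygens, by a phenoxide flanked by two methoxy groups, may be too slow, so that the activated alcohol is consumed by the reduced azodicarboxylate or by elimination.
 Fallback (the glyceryl unit is brought in as a malonate): it sets out from acetosyringone 1 and comes back at ketone 3.
 - Phenol 1 is O-alkylated with diethyl bromomalonate (K2CO3, acetone) to diethyl 2-(4-acetyl-2,6-dimethoxyphenoxy)malonate F10.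
 - LiAlH4 (THF, 0 °C) reduces both esters and the ketone to the triol 2-[4-(1-hydroxyethyl)-2,6-dimethoxyphenoxy]propane-1,3-diol F11.
 - 2,2-Dimethoxypropane with PPTS in acetone closes the 1,3-dioxane on the primary diol to give 1-{4-[(2,2-dimethyl-1,3-dioxan-5-yl)oxy]-3,5-dimethoxyphenyl}ethan-1-ol F12.
 - MnO2 (CH2Cl2) reoxidises the benzylic alcohol and returns ketone 3.

**Further compounds**
F1 | step 7 | ethyl {4-[3-(tert-butyldimethylsilyloxy)propyl]-2,6-dimethoxyphenoxy}acetate | CCOC(=O)COc1c(OC)cc(CCCO[Si](C)(C)C(C)(C)C)cc1OC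
F2 | step 7 | {4-[3-(tert-butyldimethylsilyloxy)propyl]-2,6-dimethoxyphenoxy}acetic acid | OC(=O)COc1c(OC)cc(CCCO[Si](C)(C)C(C)(C)C)cc1OC
F3 | step 7 | {4-[3-(tert-butyldimethylsilyloxy)propyl]-2,6-dimethoxyphenoxy}acetic pivalic anhydride | CC(C)(C)C(=O)OC(=O)COc1c(OC)cc(CCCO[Si](C)(C)C(C)(C)C)cc1OC
F4 | step 7 | (4S)-4-benzyl-3-({4-[3-(tert-butyldimethylsilyloxy)propyl]-2,6-dimethoxyphenoxy}acetyl)oxazolidin-2-one | O=C(COc1c(OC)cc(CCCO[Si](C)(C)C(C)(C)C)cc1OC)N1[C@@H](Cc2ccccc2)COC1=O
F5 | step 7 | 4-[(2,2-dimethyl-1,3-dioxan-5-yl)oxy]-3,5-dimethoxybenzaldehyde | O=Cc1cc(OC)c(OC2COC(C)(C)OC2)c(OC)c1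
F6 | step 7 | (4S)-4-benzyl-3-[(2S,3R)-2-{4-[3-(tert-butyldimethylsilyloxy)propyl]-2,6-dimethoxyphenoxy}-3-{4-[(2,2-dimethyl-1,3-dioxan-5-yl)oxy]-3,5-dimethoxyphenyl}-3-hydroxypropanoyl]oxazolidin-2-one | COc1cc([C@@H](O)[C@@H](C(=O)N2[C@@H](Cc3ccccc3)COC2=O)Oc2c(OC)cc(CCCO[Si](C)(C)C(C)(C)C)cc2OC)cc(OC)c1OC1COC(C)(C)OC1
F7 | step 7 | (1R,2R)-2-{4-[3-(tert-butyldimethylsilyloxy)propyl]-2,6-dimethoxyphenoxy}-1-{4-[(2,2-dimethyl-1,3-dioxan-5-yl)oxy]-3,5-dimethoxyphenyl}propane-1,3-diol | COc1cc([C@@H](O)[C@@H](CO)Oc2c(OC)cc(CCCO[Si](C)(C)C(C)(C)C)cc2OC)cc(OC)c1OC1COC(C)(C)OC1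
F8 | step 9 | (1S,2R)-3-(tert-butyldimethylsilyloxy)-2-{4-[3-(tert-butyldimethylsilyloxy)propyl]-2,6-dimethoxyphenoxy}-1-{4-[(2,2-dimethyl-1,3-dioxan-5-yl)oxy]-3,5-dimethoxyphenyl}propan-1-ol | COc1cc([C@H](O)[C@@H](CO[Si](C)(C)C(C)(C)C)Oc2c(OC)cc(CCCO[Si](C)(C)C(C)(C)C)cc2OC)cc(OC)c1OC1COC(C)(C)OC1
F9 | step 9 | (1R,2R)-3-(tert-butyldimethylsilyloxy)-2-{4-[3-(tert-butyldimethylsilyloxy)propyl]-2,6-dimethoxyphenoxy}-1-{4-[(2,2-dimethyl-1,3-dioxan-5-yl)oxy]-3,5-dimethoxyphenyl}propyl 4-nitrobenzoate | COc1cc([C@@H](OC(=O)c2ccc(cc2)[N+](=O)[O-])[C@@H](CO[Si](C)(C)C(C)(C)C)Oc2c(OC)cc(CCCO[Si](C)(C)C(C)(C)C)cc2OC)cc(OC)c1OC1COC(C)(C)OC1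
F10 | step 1 | diethyl 2-(4-acetyl-2,6-dimethoxyphenoxy)malonate | CCOC(=O)C(Oc1c(OC)cc(cc1OC)C(C)=O)C(=O)OCC
F11 | step 1 | 2-[4-(1-hydroxyethyl)-2,6-dimethoxyphenoxy]propane-1,3-diol (racemic) | CC(O)c1cc(OC)c(OC(CO)CO)c(OC)c1
F12 | step 1 | 1-{4-[(2,2-dimethyl-1,3-dioxan-5-yl)oxy]-3,5-dimethoxyphenyl}ethan-1-ol (racemic) | CC(O)c1cc(OC)c(OC2COC(C)(C)OC2)c(OC)c1
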